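**Plan**

1. Retrosynthesis: the three benzyl ethers are removed last. Ring C (the pyranone) is opened at the O1–C2 ketal bond to a C2 methyl ketal and a ring A phenol, and the C4–C4a bond is cut to a ring A aryllithium and a C3 methyl ester. The C2–C3 bond of the dihydrofuran is cut photochemically to a ring D glyoxylate whose O7' carries the mixed methyl acetal of the ring B aldehyde. C8'–C3 goes back to an 8'-lithioflavan and dimethyl oxalate, and O7'–C2 to a phenoxide and an α-chlorobenzyl methyl ether.
2. Enabling feature: in the furan fused to ring D (the flavan benzene ring), C3 is a tertiary alcohol bonded to ring D carbon C8' and C2 is an O-benzylic ketal carbon bonded to O7'. This is the pattern left when the carbonyl oxygen of an ortho-alkoxyaryl ketone takes the δ-hydrogen of the alkoxy group and the 1,5-biradical closes.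
3. C4 passes through the photoreaction as a methyl ester, so the chromophore has a single abstracting carbonyl (a 1,2-diketone would offer a second oxygen and a six-membered closure). Ring A is added afterwards.
4. Forward order: flavan from (S)-naringenin by C4 deoxygenation, then C8' bromination, O7' acetal and glyoxylate; dihydrofuran by Norrish–Yang cyclization; ring A ketone by aryllithium acylation; ring C by acid ketal exchange; hydrogenolysis.
5. Stereochemistry: C2' comes from (S)-naringenin. C3 arises in the photocyclization without control from the remote centre, and the epimers are separated. C2 follows C3 because ring C can only be cis-fused.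

Key step: step 10

Assumption: (S)-naringenin is used enantiomerically pure, and the enantiomeric purity of the flavan is checked at compound 6 on a chiral stationary phase.
Locants: unprimed C2, C3, C4 and rings A and B belong to the chromanone unit of the target, and primed locants to the flavan unit. In the furo[2,3-h]chromene names of 16, 20 and 21, C8 is the future C2, C9 the future C3 and C2 the flavan C2'.

**Step 1**
Reactants: 1 (S)-naringenin, (2S)-5,7-dihydroxy-2-(4-hydroxyphenyl)chroman-4-one
Product: 2 (2S)-5-hydroxy-2-(4-hydroxyphenyl)-7-(methoxymethoxy)chroman-4-one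
Conditions: MOMCl (1.05 equiv), iPr2NEt, THF/DMF, 0 °C
Reagents that add atoms: chloromethyl methyl ether, COCCl
Why: O-alkylation of a phenoxide by an α-chloro ether (Williamson type); the 7-OH, para to the carbonyl, is the most acidic phenol and reacts first, the 5-OH is chelated to the ketone, and an amine base at 0 °C should not open the flavanone, so C2 keeps its configuration.

**Step 2**
Reactants: 2 (2S)-5-hydroxy-2-(4-hydroxyphenyl)-7-(methoxymethoxy)chroman-4-one
Product: 3 (2S)-2-[4-(benzyloxy)phenyl]-5-hydroxy-7-(methoxymethoxy)chroman-4-one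
Conditions: BnOH, PPh3, DIAD, THF, 0 °C to rt
Reagents that add atoms: benzyl alcohol, OCc1ccccc1
Why: Mitsunobu etherification of the only unchelated phenol; it avoids carbonate base and heat, which open 5-hydroxyflavanones to chalcones and would racemize C2.

**Step 3**
Reactants: 3 (2S)-2-[4-(benzyloxy)phenyl]-5-hydroxy-7-(methoxymethoxy)chroman-4-one
Product: 5 (2S)-2-[4-(benzyloxy)phenyl]-7-(methoxymethoxy)chroman-5-ol, via 5-O-ethyl carbonate 4 (not isolated)
Conditions: ClCO2Et, Et3N, THF, 0 °C; filter; NaBH4, THF/H2O, 0 °C to rt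
Reagents that add atoms: none
Why: Carbonate-assisted borohydride deoxygenation of an ortho-hydroxyaryl ketone: hydride reduces the ketone, the carbonate shifts to the benzylic alkoxide and is expelled to an ortho-quinone methide, and a second hydride reduces this to the methylene, which leaves C2 untouched and removes any later path to ring opening.

**Step 4**
Reactants: 5 (2S)-2-[4-(benzyloxy)phenyl]-7-(methoxymethoxy)chroman-5-ol
Product: 6 (2S)-5-(benzyloxy)-2-[4-(benzyloxy)phenyl]-7-(methoxymethoxy)chromane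
Conditions: BnBr, K2CO3, DMF, rt
Reagents that add atoms: benzyl bromide, BrCc1ccccc1
Why: Williamson ether synthesis on the single free phenol; the flavan no longer has a carbonyl, so base cannot affect C2.

**Step 5**
Reactants: 6 (2S)-5-(benzyloxy)-2-[4-(benzyloxy)phenyl]-7-(methoxymethoxy)chromane
Product: 7 (2S)-5-(benzyloxy)-2-[4-(benzyloxy)phenyl]-8-bromo-7-(methoxymethoxy)chromane
Conditions: NBS (1.0 equiv), CH2Cl2, −78 to −20 °C
Reagents that add atoms: N-bromosuccinimide, O=C1CCC(=O)N1Br
Why: Electrophilic aromatic bromination, which in 5,7-dialkoxyflavans goes to C8 (between O7 and the ring oxygen) in preference to C6 (between two freely rotating ethers); one equivalent at low temperature should avoid dibromination.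

**Step 6**
Reactants: 7 (2S)-5-(benzyloxy)-2-[4-(benzyloxy)phenyl]-8-bromo-7-(methoxymethoxy)chromane
Product: 8 (2S)-5-(benzyloxy)-2-[4-(benzyloxy)phenyl]-8-bromochroman-7-ol
Conditions: HCl (2 M), MeOH/THF, 40 °C
Reagents that add atoms: none
Why: Acid-catalysed transacetalization of the MOM ether to methanol; benzyl ethers, the aryl bromide and the flavan ether are inert to dilute methanolic HCl.

**Step 7**
Reactants: 9 4-(benzyloxy)benzaldehyde
Product: 10 1-(benzyloxy)-4-(dimethoxymethyl)benzene
Conditions: HC(OMe)3, p-TsOH (cat.), MeOH, rt; Et3N quench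
Reagents that add atoms: trimethyl orthoformate, COC(OC)OC
Why: Acid-catalysed acetalization driven by the orthoformate as water scavenger.

**Step 8**
Reactants: 8 (2S)-5-(benzyloxy)-2-[4-(benzyloxy)phenyl]-8-bromochroman-7-ol; 10 1-(benzyloxy)-4-(dimethoxymethyl)benzene
Product: 12 (2S)-5-(benzyloxy)-2-[4-(benzyloxy)phenyl]-7-{[4-(benzyloxy)phenyl](methoxy)methoxy}-8-bromochromane (both acetal epimers), via α-chloro ether 11 (not isolated)
Conditions: 10, AcCl, SOCl2 (cat.), CH2Cl2, rt, evaporate; then 8, NaH, THF/DMF, 0 °C; NaHCO3 work-up, Et3N-deactivated silica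
Reagents that add atoms: none
Why: Acetyl chloride converts the dimethyl acetal into the α-chloro ether (acetal–acyl halide exchange), which O-alkylates the sodium phenoxide through its oxocarbenium ion pair; the mixed acetal is stable to base and both epimers serve.

**Step 9**
Reactants: 12 (2S)-5-(benzyloxy)-2-[4-(benzyloxy)phenyl]-7-{[4-(benzyloxy)phenyl](methoxy)methoxy}-8-bromochromane; 13 dimethyl oxalate
Product: 15 methyl 2-[(2S)-5-(benzyloxy)-2-[4-(benzyloxy)phenyl]-7-{[4-(benzyloxy)phenyl](methoxy)methoxy}chroman-8-yl]-2-oxoacetate, via 8-lithiochromane 14 (not isolated)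
Conditions: n-BuLi, THF, −78 °C; cannulate into (CO2Me)2 (3 equiv), THF, −78 °C; pH 7 buffer
Reagents that add atoms: none
Why: Bromine–lithium exchange outruns deprotonation at −78 °C, and inverse addition of the aryllithium to excess dimethyl oxalate should stop at the α-keto ester because the tetrahedral adduct persists until work-up.

**Step 10**
Reactants: 15 methyl 2-[(2S)-5-(benzyloxy)-2-[4-(benzyloxy)phenyl]-7-{[4-(benzyloxy)phenyl](methoxy)methoxy}chroman-8-yl]-2-oxoacetate
Product: 16 methyl (2S,8S,9S)-5-(benzyloxy)-2,8-bis[4-(benzyloxy)phenyl]-9-hydroxy-8-methoxy-3,4,8,9-tetrahydro-2H-furo[2,3-h]chromene-9-carboxylate (its C8 epimer is equally usable)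
Conditions: hν (365 nm, Pyrex), degassed benzene (0.01 M) over solid K2CO3, 20 °C
Reagents that add atoms: none
Why: Excitation of the n,π* band of the aryl glyoxylate gives a triplet in which only the ketone oxygen on the carbon bonded to ring D can abstract (the ester carbonyl is photochemically inert); this oxygen takes the acetal hydrogen on the carbon attached to O7' through a seven-membered transition state (1,6-hydrogen transfer from the δ-carbon) and gives a triplet 1,5-biradical made of a ketyl carbon and a doubly oxygen-stabilized benzylic carbon. After intersystem crossing the two radical carbons recombine, which forms the C8–C9 bond and closes the five-membered dihydrofuran as the only new ring (collapse of a 1,5-biradical, the Norrish–Yang mode). The closest known reactions are the photocyclization of ortho-benzyloxyphenyl glyoxylates and ortho-alkoxyphenyl ketones to 3-hydroxy-2,3-dihydrobenzofurans, and Yang cyclizations in which an acetal hydrogen is abstracted and a ketal carbon results. C9 forms without control from the remote flavan centre, so both C9 epimers are expected and the (9S) series is taken on after chromatographic separation, whereas the configuration at the ketal carbon C8 does not matter because step 13 re-forms that centre. Site selectivity rests on the substrate: the acetal C–H is the weakest and the only δ-hydrogen within reach, the benzyl ether on O5' is para to the ketone, the flavan C2'–H is held on the far side by the pyran ring, and the methyl ester has only strong primary C–H bonds. Long-wavelength light and a base-buffered medium should keep the mixed acetal and the benzyl ethers intact.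

**Step 11**
Reactants: 17 phloroglucinol
Product: 18 1,3,5-tris(methoxymethoxy)benzene
Conditions: MOMCl (3.5 equiv), iPr2NEt, CH2Cl2, 0 °C to rt
Reagents that add atoms: chloromethyl methyl ether, COCCl
Why: Threefold O-alkylation of the phenol with an α-chloro ether under amine base.

**Step 12**
Reactants: 16 methyl (2S,8S,9S)-5-(benzyloxy)-2,8-bis[4-(benzyloxy)phenyl]-9-hydroxy-8-methoxy-3,4,8,9-tetrahydro-2H-furo[2,3-h]chromene-9-carboxylate; 18 1,3,5-tris(methoxymethoxy)benzene
Product: 20 [(2S,8S,9R)-5-(benzyloxy)-2,8-bis[4-(benzyloxy)phenyl]-9-hydroxy-8-methoxy-3,4,8,9-tetrahydro-2H-furo[2,3-h]chromen-9-yl][2,4,6-tris(methoxymethoxy)phenyl]methanone, via aryllithium 19 (not isolated)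
Conditions: 18 (3 equiv), n-BuLi, THF, 0 °C; then 16, THF, −78 to −30 °C; pH 7 buffer
Reagents that add atoms: none
Why: Directed ortho-lithiation between two MOM ethers gives the aryllithium, one equivalent of which deprotonates the tertiary alcohol while a second acylates on the methyl ester (organolithium ester-to-ketone acylation); the resulting ketone lies between a quaternary carbon and a 2,6-disubstituted ring and should not add a second aryl group.

**Step 13**
Reactants: 20 [(2S,8S,9R)-5-(benzyloxy)-2,8-bis[4-(benzyloxy)phenyl]-9-hydroxy-8-methoxy-3,4,8,9-tetrahydro-2H-furo[2,3-h]chromen-9-yl][2,4,6-tris(methoxymethoxy)phenyl]methanone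
Product: 22 tri-O-benzyl ether of the target (benzyl on the ring B phenol, on O5' and on the phenol of the flavan 2'-aryl group; (2R,3R,2'S)), via triphenol methyl ketal 21 (not isolated)
Conditions: HCl (3 M aq), MeOH/THF, 40 °C; evaporate; CSA (cat.), CH2Cl2, 4 Å MS, rt
Reagents that add atoms: none
Why: Acid methanolysis removes the three MOM ethers, and a ring A phenol ortho to the ketone then captures the aryl-stabilized oxocarbenium ion formed from the methyl ketal (ketal exchange, six-membered ring closure); the new ring can only be cis-fused, so C2 takes the configuration dictated by C3 whichever ketal epimer enters.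

**Step 14**
Reactants: 22 tri-O-benzyl ether of the target
Product: 23 CNP0208300.2, (2R,3R,2'S)
Conditions: H2 (1 atm), Pd/C (10% palladium on carbon), EtOAc/MeOH, rt
Reagents that add atoms: none
Why: Hydrogenolysis of the three aryl benzyl ethers under neutral conditions; the chelated aryl ketone, the diaryl ketal, the tertiary alcohol and the flavan C–O bond are expected to survive, as such groups do in debenzylations of doubly linked flavonoid dimers.

**Compound list**

1 | (S)-naringenin | O=C1C[C@@H](c2ccc(O)cc2)Oc2cc(O)cc(O)c12 | starting material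
2 | (2S)-5-hydroxy-2-(4-hydroxyphenyl)-7-(methoxymethoxy)chroman-4-one | O=C1C[C@@H](c2ccc(O)cc2)Oc2cc(OCOC)cc(O)c12 | intermediate
3 | (2S)-2-[4-(benzyloxy)phenyl]-5-hydroxy-7-(methoxymethoxy)chroman-4-one | O=C1C[C@@H](c2ccc(OCc3ccccc3)cc2)Oc2cc(OCOC)cc(O)c12 | intermediate
4 | (2S)-2-[4-(benzyloxy)phenyl]-7-(methoxymethoxy)-4-oxochroman-5-yl ethyl carbonate | O=C1C[C@@H](c2ccc(OCc3ccccc3)cc2)Oc2cc(OCOC)cc(OC(=O)OCC)c12 | intermediate
5 | (2S)-2-[4-(benzyloxy)phenyl]-7-(methoxymethoxy)chroman-5-ol | COCOc1cc(O)c2c(c1)O[C@H](c1ccc(OCc3ccccc3)cc1)CC2 | intermediate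
6 | (2S)-5-(benzyloxy)-2-[4-(benzyloxy)phenyl]-7-(methoxymethoxy)chromane | COCOc1cc(OCc2ccccc2)c2c(c1)O[C@H](c1ccc(OCc3ccccc3)cc1)CC2 | intermediate
7 | (2S)-5-(benzyloxy)-2-[4-(benzyloxy)phenyl]-8-bromo-7-(methoxymethoxy)chromane | COCOc1cc(OCc2ccccc2)c2c(c1Br)O[C@H](c1ccc(OCc3ccccc3)cc1)CC2 | intermediate
8 | (2S)-5-(benzyloxy)-2-[4-(benzyloxy)phenyl]-8-bromochroman-7-ol | Oc1cc(OCc2ccccc2)c2c(c1Br)O[C@H](c1ccc(OCc3ccccc3)cc1)CC2 | intermediate
9 | 4-(benzyloxy)benzaldehyde | O=Cc1ccc(OCc2ccccc2)cc1 | starting material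
10 | 1-(benzyloxy)-4-(dimethoxymethyl)benzene | COC(OC)c1ccc(OCc2ccccc2)cc1 | intermediate
11 | 1-(benzyloxy)-4-[chloro(methoxy)methyl]benzene (racemic) | COC(Cl)c1ccc(OCc2ccccc2)cc1 | intermediate
12 | (2S)-5-(benzyloxy)-2-[4-(benzyloxy)phenyl]-7-{[4-(benzyloxy)phenyl](methoxy)methoxy}-8-bromochromane, both acetal epimers | COC(Oc1cc(OCc2ccccc2)c2c(c1Br)O[C@H](c1ccc(OCc3ccccc3)cc1)CC2)c1ccc(OCc2ccccc2)cc1 | intermediate
13 | dimethyl oxalate | COC(=O)C(=O)OC | starting material
14 | 8-lithio analogue of 12 | [Li]c1c(OC(OC)c2ccc(OCc3ccccc3)cc2)cc(OCc2ccccc2)c2c1O[C@H](c1ccc(OCc3ccccc3)cc1)CC2 | intermediate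
15 | methyl 2-[(2S)-5-(benzyloxy)-2-[4-(benzyloxy)phenyl]-7-{[4-(benzyloxy)phenyl](methoxy)methoxy}chroman-8-yl]-2-oxoacetate, both acetal epimers | COC(=O)C(=O)c1c(OC(OC)c2ccc(OCc3ccccc3)cc2)cc(OCc2ccccc2)c2c1O[C@H](c1ccc(OCc3ccccc3)cc1)CC2 | intermediate
16 | methyl (2S,8S,9S)-5-(benzyloxy)-2,8-bis[4-(benzyloxy)phenyl]-9-hydroxy-8-methoxy-3,4,8,9-tetrahydro-2H-furo[2,3-h]chromene-9-carboxylate (8-OMe cis to the ester; C8 epimer equally usable) | COC(=O)[C@]1(O)c2c(O[C@@]1(OC)c3ccc(OCc4ccccc4)cc3)cc(OCc3ccccc3)c3c2O[C@H](c2ccc(OCc4ccccc4)cc2)CC3 | intermediate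
17 | phloroglucinol | Oc1cc(O)cc(O)c1 | starting material
18 | 1,3,5-tris(methoxymethoxy)benzene | COCOc1cc(OCOC)cc(OCOC)c1 | intermediate
19 | 2,4,6-tris(methoxymethoxy)phenyllithium | [Li]c1c(OCOC)cc(OCOC)cc1OCOC | intermediate
20 | [(2S,8S,9R)-5-(benzyloxy)-2,8-bis[4-(benzyloxy)phenyl]-9-hydroxy-8-methoxy-3,4,8,9-tetrahydro-2H-furo[2,3-h]chromen-9-yl][2,4,6-tris(methoxymethoxy)phenyl]methanone | O=C(c1c(OCOC)cc(OCOC)cc1OCOC)[C@]1(O)c2c(O[C@@]1(OC)c3ccc(OCc4ccccc4)cc3)cc(OCc3ccccc3)c3c2O[C@H](c2ccc(OCc4ccccc4)cc2)CC3 | intermediate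
21 | [(2S,8S,9R)-5-(benzyloxy)-2,8-bis[4-(benzyloxy)phenyl]-9-hydroxy-8-methoxy-3,4,8,9-tetrahydro-2H-furo[2,3-h]chromen-9-yl](2,4,6-trihydroxyphenyl)methanone | O=C(c1c(O)cc(O)cc1O)[C@]1(O)c2c(O[C@@]1(OC)c3ccc(OCc4ccccc4)cc3)cc(OCc3ccccc3)c3c2O[C@H](c2ccc(OCc4ccccc4)cc2)CC3 | intermediate
22 | tri-O-benzyl ether of the target (benzyl on the ring B phenol, O5' and the flavan 2'-aryl phenol; (2R,3R,2'S), 3-OH cis to the 2-aryl group) | O=C1c2c(O)cc(O)cc2O[C@@]2(c3ccc(OCc4ccccc4)cc3)Oc3cc(OCc4ccccc4)c4c(c3[C@@]12O)O[C@H](c1ccc(OCc2ccccc2)cc1)CC4 | intermediate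
23 | CNP0208300.2, (2R,3R,2'S) | O=C1c2c(O)cc(O)cc2O[C@@]2(c3ccc(O)cc3)Oc3cc(O)c4c(c3[C@@]12O)O[C@H](c1ccc(O)cc1)CC4 | target

**Step count and risks**

Total step count: 14. Longest linear sequence: 12 steps (steps 1 to 6, 8, 9, 10, 12, 13, 14).

Steps most likely to fail:

Step 10. The electron-rich aryl glyoxylate may have a charge-transfer lowest triplet that abstracts hydrogen slowly, so that unproductive decay, reverse hydrogen transfer in the biradical or gradual loss of the acetal outruns cyclization; the C9 epimers may also resist separation. The fallback sets out from 7 and comes back at 16; it reaches the ketal and carbinol centres by epoxidation instead of biradical coupling. Copper-free Sonogashira coupling of 7 with commercial 1-(benzyloxy)-4-ethynylbenzene (PdCl2(MeCN)2, XPhos, Cs2CO3, MeCN, 80 °C) would give (2S)-5-(benzyloxy)-2-[4-(benzyloxy)phenyl]-8-{[4-(benzyloxy)phenyl]ethynyl}-7-(methoxymethoxy)chromane F1. Methanolic HCl would free (2S)-5-(benzyloxy)-2-[4-(benzyloxy)phenyl]-8-{[4-(benzyloxy)phenyl]ethynyl}chroman-7-ol F2. Carbonylative annulation of this ortho-alkynylphenol (PdI2, thiourea, CBr4, Cs2CO3, CO, MeOH, 40 °C) would give methyl (2S)-5-(benzyloxy)-2,8-bis[4-(benzyloxy)phenyl]-3,4-dihydro-2H-furo[2,3-h]chromene-9-carboxylate F3. Dimethyldioxirane in acetone at −20 °C would epoxidize the furan C8=C9 bond to the 8,9-epoxide F4 (both faces), and added methanol would open it at the ketal carbon to give 16 together with its C9 epimer series, to be separated as in the main route.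

Step 12. After deprotonation of the tertiary alcohol, addition of the di-ortho-substituted aryllithium to the neopentyl-type ester may stall, or the alkoxide may open the neighbouring ketal on warming. The fallback sets out from 16 and comes back at 20; it adds the aryllithium to an aldehyde instead of an ester. LiAlH4 (THF, 0 °C) would reduce 16 to (2S,8S,9R)-5-(benzyloxy)-2,8-bis[4-(benzyloxy)phenyl]-9-(hydroxymethyl)-8-methoxy-3,4,8,9-tetrahydro-2H-furo[2,3-h]chromen-9-ol F5. Parikh–Doering oxidation of the primary alcohol (SO3·pyridine, DMSO, iPr2NEt) would give the 9-hydroxy-9-carbaldehyde F6. Aryllithium 19 (2.5 equiv, THF, −78 °C) would add to give the 9-[hydroxy(2,4,6-tris(methoxymethoxy)phenyl)methyl] diol F7 as a mixture of carbinol epimers, and IBX in DMSO would oxidize the secondary alcohol to 20.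

Step 13. The acid needed for MOM cleavage may also ionize the ketal in a way that leads to an acyloin-type 1,2-shift or to opening of the flavan ether, and closure may stop at the methyl ketal. The fallback sets out from 16 and comes back at 23; it carries ring A as benzyl ethers so that no strong acid is needed. Commercial 1,3,5-tris(benzyloxy)benzene would be brominated (NBS, CH2Cl2, 0 °C) to 2-bromo-1,3,5-tris(benzyloxy)benzene F8. n-BuLi (THF, −78 °C) would give 2,4,6-tris(benzyloxy)phenyllithium F9, which would acylate on the ester of 16 to give the hexa-O-benzyl ketone F10. Hydrogenolysis (H2, Pd/C, EtOAc/MeOH) would give the hexaphenol methyl ketal F11, and a catalytic amount of PPTS in acetone at rt would close ring C to give 23.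

**Further compounds**

F1 | step 10 | (2S)-5-(benzyloxy)-2-[4-(benzyloxy)phenyl]-8-{[4-(benzyloxy)phenyl]ethynyl}-7-(methoxymethoxy)chromane | COCOc1cc(OCc2ccccc2)c2c(c1C#Cc1ccc(OCc3ccccc3)cc1)O[C@H](c1ccc(OCc3ccccc3)cc1)CC2
F2 | step 10 | (2S)-5-(benzyloxy)-2-[4-(benzyloxy)phenyl]-8-{[4-(benzyloxy)phenyl]ethynyl}chroman-7-ol | Oc1cc(OCc2ccccc2)c2c(c1C#Cc1ccc(OCc3ccccc3)cc1)O[C@H](c1ccc(OCc3ccccc3)cc1)CC2
F3 | step 10 | methyl (2S)-5-(benzyloxy)-2,8-bis[4-(benzyloxy)phenyl]-3,4-dihydro-2H-furo[2,3-h]chromene-9-carboxylate | COC(=O)c1c(-c2ccc(OCc3ccccc3)cc2)oc2cc(OCc3ccccc3)c3c(c12)O[C@H](c1ccc(OCc2ccccc2)cc1)CC3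
F4 | step 10 | 8,9-epoxide of F3 (both faces) | COC(=O)C12OC1(c1ccc(OCc3ccccc3)cc1)Oc1cc(OCc3ccccc3)c3c(c12)O[C@H](c1ccc(OCc2ccccc2)cc1)CC3
F5 | step 12 | (2S,8S,9R)-5-(benzyloxy)-2,8-bis[4-(benzyloxy)phenyl]-9-(hydroxymethyl)-8-methoxy-3,4,8,9-tetrahydro-2H-furo[2,3-h]chromen-9-ol | OC[C@]1(O)c2c(O[C@@]1(OC)c3ccc(OCc4ccccc4)cc3)cc(OCc3ccccc3)c3c2O[C@H](c2ccc(OCc4ccccc4)cc2)CC3
F6 | step 12 | 9-hydroxy-9-carbaldehyde corresponding to F5 | O=C[C@]1(O)c2c(O[C@@]1(OC)c3ccc(OCc4ccccc4)cc3)cc(OCc3ccccc3)c3c2O[C@H](c2ccc(OCc4ccccc4)cc2)CC3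
F7 | step 12 | 9-[hydroxy(2,4,6-tris(methoxymethoxy)phenyl)methyl] diol, carbinol epimers | OC(c1c(OCOC)cc(OCOC)cc1OCOC)[C@]1(O)c2c(O[C@@]1(OC)c3ccc(OCc4ccccc4)cc3)cc(OCc3ccccc3)c3c2O[C@H](c2ccc(OCc4ccccc4)cc2)CC3
F8 | step 13 | 2-bromo-1,3,5-tris(benzyloxy)benzene | Brc1c(OCc2ccccc2)cc(OCc2ccccc2)cc1OCc1ccccc1
F9 | step 13 | 2,4,6-tris(benzyloxy)phenyllithium | [Li]c1c(OCc2ccccc2)cc(OCc2ccccc2)cc1OCc1ccccc1
F10 | step 13 | hexa-O-benzyl ketone (analogue of 20 with benzyl ethers on ring A) | O=C(c1c(OCc2ccccc2)cc(OCc2ccccc2)cc1OCc1ccccc1)[C@]1(O)c2c(O[C@@]1(OC)c3ccc(OCc4ccccc4)cc3)cc(OCc3ccccc3)c3c2O[C@H](c2ccc(OCc4ccccc4)cc2)CC3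
F11 | step 13 | hexaphenol methyl ketal | O=C(c1c(O)cc(O)cc1O)[C@]1(O)c2c(O[C@@]1(OC)c3ccc(O)cc3)cc(O)c3c2O[C@H](c2ccc(O)cc2)CC3
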